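## Retrosynthetic overview
1. The last bond made is the depside ester C–O bond. Cutting it gives the ring A acid (chlorohaematommic acid) and the ring B phenol (methyl 5-chloro-β-orcinolcarboxylate), which is acylated at its non-chelated 4-OH.
2. The ring A acid comes from methyl orsellinate by C5 chlorination, C3 formylation and ester cleavage. The ring B phenol comes from methyl atratate by chlorination of its only free position.
3. Both benzene rings come from 2,4-dioxocyclohexanecarboxylates by halogenation–dehydrohalogenation.
4. The key C–C bond (C1–C6 of each ring) is made by an intermolecular Michael addition, followed in the same pot by Claisen/Dieckmann closure. The partners are methyl acetoacetate + methyl crotonate (ring A) and dimethyl malonate + hex-4-en-3-one (ring B).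
5. Ring A (steps 1–2) and ring B (steps 6–7) are built in parallel and joined in step 9.

Assumption: the target has no stereocentre and no isolable stereogenic axis, so the SMILES describes one achiral compound and no asymmetric step is needed. The stereocentres of the cyclohexanedione intermediates are transient and vanish on aromatisation.

Numbering used in the text (resorcylate numbering): C1 carries the ester or acid carbon, C2 and C4 the hydroxyls, C6 the methyl. Systematic names are in the compound list.

## Route

Step 1
Reactants: 1 methyl acetoacetate; 2 methyl (E)-but-2-enoate (methyl crotonate)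
Product: 5 methyl 2-methyl-4,6-dioxocyclohexane-1-carboxylate (methyl dihydroorsellinate), via Michael adduct 3 (not isolated), via sodium enolate 4 (not isolated)
Conditions: NaOMe (1.1 equiv), MeOH, reflux, 16 h; then 2 M HCl, 0 °C
Reagents that add atoms: none
Why: Intermolecular Michael addition of the acetoacetate enolate to the crotonate β-carbon makes the C1–C6 bond, the methyl-ketone enolate of 3 then closes the ring by a Dieckmann-type Claisen condensation, irreversible deprotonation of the 1,3-dione pulls both equilibria through, and the two new stereocentres form without control and are erased in step 2.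

Step 2
Reactants: 5 methyl 2-methyl-4,6-dioxocyclohexane-1-carboxylate
Product: 7 methyl 2,4-dihydroxy-6-methylbenzoate (methyl orsellinate), via bromodione 6 (not isolated)
Conditions: Br2 (1.0 equiv), DMF, 0 °C, 1 h; then 80 °C, 12 h
Reagents that add atoms: none
Why: Halogenation–dehydrohalogenation aromatisation, in which the dione is brominated cold at the doubly activated C3, bromide 6 loses HBr through its dienol on warming and the product tautomerises to the resorcinol, an operation routinely used for 6-alkyl-β-resorcylates that leaves no stereocentre.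

Step 3
Reactants: 7 methyl orsellinate
Product: 8 methyl 3-chloro-4,6-dihydroxy-2-methylbenzoate (methyl 5-chloroorsellinate)
Conditions: SO2Cl2 (1.0 equiv), Et2O, 0 °C to rt, 2 h; chromatography, then crystallisation
Reagents that add atoms: sulfuryl chloride, O=S(=O)(Cl)Cl
Why: Electrophilic aromatic chlorination of 6-alkyl-2,4-dihydroxybenzoates with SO2Cl2 in ether goes mainly to C5, para to the chelated 2-OH and ortho to the free 4-OH, and the minor 3-chloro and 3,5-dichloro esters are separable.

Step 4
Reactants: 8 methyl 5-chloroorsellinate
Product: 10 methyl 3-chloro-5-formyl-4,6-dihydroxy-2-methylbenzoate (methyl chlorohaematommate), via alpha-chloro ether 9 (not isolated)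
Conditions: Cl2CHOMe (1.5 equiv), TiCl4 (3.5 equiv), CH2Cl2, −10 °C to rt, 4 h; then ice/1 M HCl
Reagents that add atoms: dichloromethyl methyl ether, COC(Cl)Cl; water, O
Why: In this Rieche formylation the titanium-bound phenoxide delivers the chloro(methoxy)carbenium ion to C3, the only unsubstituted ring carbon (ortho to both hydroxyls, para to the methyl, meta to the ester), and chloro ether 9 is hydrolysed to the aldehyde on work-up.

Step 5
Reactants: 10 methyl chlorohaematommate
Product: 12 3-chloro-5-formyl-4,6-dihydroxy-2-methylbenzoic acid (chlorohaematommic acid), via acylium salt 11 (not isolated)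
Conditions: conc. H2SO4, 0 °C to 20 °C, 1–2 h; poured onto ice, filtered cold
Reagents that add atoms: water, O
Why: In this AAC1 ester cleavage the di-ortho-substituted, electron-rich ester ionises in cold sulfuric acid to acylium ion 11, which water captures on quenching, so the hindered carbonyl needs no tetrahedral pathway and the fully substituted ring can be neither sulfonated nor alkylated by the aldehyde.

Step 6
Reactants: 13 dimethyl malonate; 14 (E)-hex-4-en-3-one
Product: 17 methyl 3,6-dimethyl-2,4-dioxocyclohexane-1-carboxylate, via Michael adduct 15 (not isolated), via sodium enolate 16 (not isolated)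
Conditions: NaOMe (1.1 equiv), MeOH, 0 °C then reflux, 4 h; then 2 M HCl, 0 °C
Reagents that add atoms: none
Why: Intermolecular Michael addition of the malonate anion to the enone makes the C1–C6 bond, the ethyl-ketone enolate of 15 then attacks one malonate ester in an intramolecular Claisen condensation (only the six-membered closure is possible), formation of dione enolate 16 drives the sequence, and the three uncontrolled stereocentres are erased in step 7.

Step 7
Reactants: 17 methyl 3,6-dimethyl-2,4-dioxocyclohexane-1-carboxylate
Product: 19 methyl 2,4-dihydroxy-3,6-dimethylbenzoate (methyl atratate), via bromodione 18 (not isolated)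
Conditions: NBS (1.0 equiv), DMF, 0 °C, 1 h; then 80 °C, 6 h
Reagents that add atoms: none
Why: Halogenation–dehydrohalogenation aromatisation with an N-haloimide, the technical way to this perfumery chemical, in which NBS brominates C3, tertiary bromide 18 ionises through its C4–C5 enol, loses the C6 proton and tautomerises to the arene.

Step 8
Reactants: 19 methyl atratate
Product: 20 methyl 3-chloro-4,6-dihydroxy-2,5-dimethylbenzoate (methyl 5-chloro-β-orcinolcarboxylate)
Conditions: SO2Cl2 (1.05 equiv), CH2Cl2/Et2O, 0 °C to rt, 2 h
Reagents that add atoms: sulfuryl chloride, O=S(=O)(Cl)Cl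
Why: Electrophilic aromatic chlorination can only occur at C5, the single free ring position, which is activated by the ortho 4-OH and the para 2-OH, so no regioisomer can form when one equivalent is used.

Step 9
Reactants: 12 chlorohaematommic acid; 20 methyl 5-chloro-β-orcinolcarboxylate (1.1 equiv)
Product: 22 methyl 3-chloro-4-[(3-chloro-5-formyl-4,6-dihydroxy-2-methylbenzoyl)oxy]-6-hydroxy-2,5-dimethylbenzoate (target), via O-acylisourea 21 (not isolated)
Conditions: DCC (1.2 equiv, added last), dry toluene/THF, 0 °C to rt, 24–48 h; filter, chromatography, crystallisation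
Reagents that add atoms: none
Why: In this carbodiimide depside esterification O-acylisourea 21 is captured by the free, acidic 4-OH of 20, whereas the 2-OH of 20 (chelated to its ester) and both hydroxyls of 12 (chelated to CHO and CO2H and flanked on both sides) are too poorly nucleophilic to compete, and no stereocentre is formed.

## Compound list
1 | methyl acetoacetate (methyl 3-oxobutanoate) | CC(=O)CC(=O)OC | starting material
2 | methyl (E)-but-2-enoate (methyl crotonate) | C/C=C/C(=O)OC | starting material
3 | dimethyl 2-acetyl-3-methylpentanedioate (Michael adduct, stereoisomer mixture, not isolated) | COC(=O)CC(C)C(C(C)=O)C(=O)OC | intermediate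
4 | sodium enolate of 5 (not isolated) | COC(=O)C1C(C)CC(=O)C=C1[O-].[Na+] | intermediate
5 | methyl 2-methyl-4,6-dioxocyclohexane-1-carboxylate (racemic, diastereomer and enol mixture) | COC(=O)C1C(C)CC(=O)CC1=O | intermediate
6 | methyl 3-bromo-6-methyl-2,4-dioxocyclohexane-1-carboxylate (not isolated) | COC(=O)C1C(C)CC(=O)C(Br)C1=O | intermediate
7 | methyl 2,4-dihydroxy-6-methylbenzoate (methyl orsellinate) | COC(=O)c1c(C)cc(O)cc1O | intermediate
8 | methyl 3-chloro-4,6-dihydroxy-2-methylbenzoate | COC(=O)c1c(C)c(Cl)c(O)cc1O | intermediate
9 | methyl 3-chloro-5-[chloro(methoxy)methyl]-4,6-dihydroxy-2-methylbenzoate (not isolated) | COC(=O)c1c(C)c(Cl)c(O)c(C(Cl)OC)c1O | intermediate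
10 | methyl 3-chloro-5-formyl-4,6-dihydroxy-2-methylbenzoate | COC(=O)c1c(C)c(Cl)c(O)c(C=O)c1O | intermediate
11 | 3-chloro-5-formyl-4,6-dihydroxy-2-methylbenzoylium hydrogen sulfate (not isolated) | Cc1c(Cl)c(O)c(C=O)c(O)c1C#[O+].OS(=O)(=O)[O-] | intermediate
12 | 3-chloro-5-formyl-4,6-dihydroxy-2-methylbenzoic acid | OC(=O)c1c(C)c(Cl)c(O)c(C=O)c1O | intermediate
13 | dimethyl malonate | COC(=O)CC(=O)OC | starting material
14 | (E)-hex-4-en-3-one | CCC(=O)/C=C/C | starting material
15 | dimethyl 2-(4-oxohexan-2-yl)propanedioate (Michael adduct, racemic, not isolated) | CCC(=O)CC(C)C(C(=O)OC)C(=O)OC | intermediate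
16 | sodium enolate of 17 (not isolated) | COC(=O)C1C(C)CC(=O)C(C)=C1[O-].[Na+] | intermediate
17 | methyl 3,6-dimethyl-2,4-dioxocyclohexane-1-carboxylate (racemic, diastereomer and enol mixture) | COC(=O)C1C(C)CC(=O)C(C)C1=O | intermediate
18 | methyl 3-bromo-3,6-dimethyl-2,4-dioxocyclohexane-1-carboxylate (not isolated) | COC(=O)C1C(C)CC(=O)C(C)(Br)C1=O | intermediate
19 | methyl 2,4-dihydroxy-3,6-dimethylbenzoate (methyl atratate) | COC(=O)c1c(C)cc(O)c(C)c1O | intermediate
20 | methyl 3-chloro-4,6-dihydroxy-2,5-dimethylbenzoate | COC(=O)c1c(C)c(Cl)c(O)c(C)c1O | intermediate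
21 | N,N'-dicyclohexyl-O-(3-chloro-5-formyl-4,6-dihydroxy-2-methylbenzoyl)isourea (not isolated) | Cc1c(Cl)c(O)c(C=O)c(O)c1C(=O)OC(=NC1CCCCC1)NC1CCCCC1 | intermediate
22 | methyl 3-chloro-4-[(3-chloro-5-formyl-4,6-dihydroxy-2-methylbenzoyl)oxy]-6-hydroxy-2,5-dimethylbenzoate (achiral) | COC(=O)c1c(C)c(Cl)c(OC(=O)c2c(C)c(Cl)c(O)c(C=O)c2O)c(C)c1O | target

## Totals and risks
Total steps: 9. Longest linear sequence: 6 steps (1, 2, 3, 4, 5, 9).

**Step 9 (depside coupling).** Phenol 20 has two ortho substituents next to the reacting hydroxyl, and acid 12 is hindered and unprotected. N-acylurea formation or self-condensation could therefore take over. The fallback sets out from 12 and 19 and comes back to the route at 22. Acid 12 is coupled under the same DCC conditions, through the same O-acylisourea 21, with the non-chlorinated phenol 19. The 4-OH of 19 has only one bulky ortho neighbour, and the product is chloroatranorin F1. In that depside ring A is fully substituted and ring B keeps a single aromatic C–H, at C5 para to the chelated hydroxyl. SO2Cl2 (1.0 equiv, CH2Cl2/Et2O, 0 °C) can therefore place the second chlorine only there, which gives 22.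

**Step 5 (ester cleavage in H2SO4).** Protodecarboxylation or loss of the formyl group could erode the yield. The fallback sets out from 8 and comes back at 12. It exchanges the ester before the aldehyde is present.
- Ester 8 is saponified (KOH, H2O/DMSO, 60 °C, cold acidification) to 3-chloro-4,6-dihydroxy-2-methylbenzoic acid F2.
- Carboxylate-selective alkylation (BnBr, KHCO3, DMF, rt) gives benzyl 3-chloro-4,6-dihydroxy-2-methylbenzoate F3.
- Casnati–Skattebøl ortho-formylation (MgCl2, Et3N, paraformaldehyde, MeCN, reflux) runs through benzyl 3-chloro-4,6-dihydroxy-5-(hydroxymethyl)-2-methylbenzoate F4 to benzyl 3-chloro-5-formyl-4,6-dihydroxy-2-methylbenzoate F5.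
- Neutral hydrogenolysis (H2 1 atm, 10% Pd/C, EtOAc, stopped after one equivalent) releases 12 without touching C–Cl or CHO.

**Step 3 (C5 versus C3 chlorination).** A poor isomer ratio would cost material. The identity of 8 is checked by NOE: its ring proton shows no contact to the ring methyl, whereas that of the 3-chloro isomer does. The fallback sets out from 7 and comes back at 10 by inverting the order of the two substitutions. Rieche formylation of 7 under the conditions of step 4 passes through methyl 3-[chloro(methoxy)methyl]-2,4-dihydroxy-6-methylbenzoate F6 and gives methyl haematommate F7. Attack between the two oxygens is favoured by titanium chelation, and the 5-formyl isomer is removed by chromatography. SO2Cl2 (1.0 equiv, Et2O, 0 °C) then chlorinates the only position left and gives 10.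

## Further compounds
F1 | step 9 | chloroatranorin, methyl 4-[(3-chloro-5-formyl-4,6-dihydroxy-2-methylbenzoyl)oxy]-2-hydroxy-3,6-dimethylbenzoate | COC(=O)c1c(C)cc(OC(=O)c2c(C)c(Cl)c(O)c(C=O)c2O)c(C)c1O
F2 | step 5 | 3-chloro-4,6-dihydroxy-2-methylbenzoic acid | OC(=O)c1c(C)c(Cl)c(O)cc1O
F3 | step 5 | benzyl 3-chloro-4,6-dihydroxy-2-methylbenzoate | O=C(OCc1ccccc1)c1c(C)c(Cl)c(O)cc1O
F4 | step 5 | benzyl 3-chloro-4,6-dihydroxy-5-(hydroxymethyl)-2-methylbenzoate | O=C(OCc1ccccc1)c1c(C)c(Cl)c(O)c(CO)c1O
F5 | step 5 | benzyl 3-chloro-5-formyl-4,6-dihydroxy-2-methylbenzoate | O=C(OCc1ccccc1)c1c(C)c(Cl)c(O)c(C=O)c1O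
F6 | step 3 | methyl 3-[chloro(methoxy)methyl]-2,4-dihydroxy-6-methylbenzoate | COC(=O)c1c(C)cc(O)c(C(Cl)OC)c1O
F7 | step 3 | methyl haematommate, methyl 3-formyl-2,4-dihydroxy-6-methylbenzoate | COC(=O)c1c(C)cc(O)c(C=O)c1O
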